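Prostanoid numbering is used: ring C8–C12 (C12 carries the acetate), upper chain C1–C7, lower chain C13–C20. Retrosynthetic cuts, in order: the C12 O–acyl bond, C7=C8 (aldol condensation), C9–C10 together with C10–C11 (C10 leaves with its chlorine), then two ring bonds of the remaining four-membered ketone ([2+2]).
Enabling feature: in the five-membered ring the C9 carbonyl, the chlorine-bearing C10 and the hydrogen-bearing C11 form a 2-chloroenone. This is what a CCl2 unit leaves after insertion into an enol ether double bond C9=C11. Removing C10 gives a cyclobutene whose parent ketone has C12 opposite the carbonyl and a mirror plane through both.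
Forward order: (Z)-non-3-en-1-ol supplies C12–C20. Its 4-methoxybenzyl ester is methylenated, dichloroketene closes the four-membered ring, dichlorocarbene widens it to the five-membered ring, and the C1–C7 enal ester from a cross metathesis is attached last at C8.
Stereochemistry: C12 (R in the target) is defined when a chiral lithium amide deprotonates one of the two enantiotopic CH2 groups of the cyclobutanone; that carbon becomes C11 and the other C8. 14Z comes with the starting alcohol, 5E from the metathesis, 7E from the E1cB dehydration.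

Key step: step 7

Assumption: the sense of induction of the chiral base on this ketone cannot be derived with certainty. The amide needed is the one that, with the octenyl chain pseudo-equatorial, prefers the proton of the CH2 group that must become C11. A test run settles the choice between the two equally available enantiomers of the amine.

Step 1
Reactants: 1 (Z)-non-3-en-1-ol
Product: 3 (Z)-non-3-enoic acid, via (Z)-non-3-enal 2 (not isolated)
Conditions: CrO3, aq. H2SO4, acetone, 0 °C
Reagents that add atoms: water (from the aqueous acid; it adds to aldehyde 2 as the hydrate), O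
Why: In the Jones oxidation the β,γ-unsaturated aldehyde is hydrated and oxidised further in acidic acetone faster than its 3Z double bond can move into conjugation, as is usual for (Z)-alk-3-en-1-ols.

Step 2
Reactants: 3 (Z)-non-3-enoic acid; 4 4-methoxybenzyl alcohol
Product: 5 4-methoxybenzyl (Z)-non-3-enoate
Conditions: DCC, DMAP (cat.), CH2Cl2, 0 °C to rt
Reagents that add atoms: none
Why: The Steglich esterification couples acid and benzylic alcohol under nearly neutral conditions, and the low temperature and catalytic amount of DMAP leave the skipped Z-alkene where it is.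

Step 3
Reactants: 5 4-methoxybenzyl (Z)-non-3-enoate
Product: 6 1-{[(4Z)-deca-1,4-dien-2-yloxy]methyl}-4-methoxybenzene
Conditions: Cp2TiMe2 (2 equiv), toluene, 70 °C, dark; filtration through basic Al2O3
Reagents that add atoms: dimethyltitanocene Cp2TiMe2, C[Ti](C)(C1C=CC=C1)C1C=CC=C1
Why: In the Petasis methylenation Cp2Ti=CH2, formed by loss of methane, exchanges the ester C=O for C=CH2 through an oxatitanacyclobutane; the reagent is not basic, so the 1,4-diene is not isomerised, and the internal alkene is inert to it.

Step 4
Reactants: 6 1-{[(4Z)-deca-1,4-dien-2-yloxy]methyl}-4-methoxybenzene; 7 trichloroacetyl chloride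
Product: 9 (±)-2,2-dichloro-3-[(4-methoxybenzyl)oxy]-3-[(Z)-oct-2-en-1-yl]cyclobutan-1-one, via dichloroketene 8 (not isolated)
Conditions: Zn(Cu), Et2O–DME, 0 °C to rt, slow addition of 7 (1.1 equiv); product used crude
Reagents that add atoms: none
Why: The ketene [2+2] cycloaddition is strongly polarised: the CH2 terminus of the enol ether attacks the ketene carbonyl carbon and the oxygen-stabilised carbon closes onto CCl2, which gives the 3-alkoxy-2,2-dichloro pattern and the four-membered ring, while the much less nucleophilic dialkyl alkene is left alone when 7 is kept near one equivalent and DME ties up ZnCl2; the product is racemic, which does not matter because its stereocentre vanishes in step 5.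

Step 5
Reactants: 9 (±)-2,2-dichloro-3-[(4-methoxybenzyl)oxy]-3-[(Z)-oct-2-en-1-yl]cyclobutan-1-one
Product: 11 3-[(4-methoxybenzyl)oxy]-3-[(Z)-oct-2-en-1-yl]cyclobutan-1-one (achiral), via monochloroketone 10 (not isolated)
Conditions: Zn(Cu), NH4Cl, MeOH, 0 °C to rt
Reagents that add atoms: none
Why: Zinc reduces each α C–Cl bond to a zinc enolate that NH4Cl protonates (reductive dehalogenation of an α-chloroketone); steps 4 and 5 together are the standard way to 3-benzyloxycyclobutanones, and the nearly neutral medium spares the tertiary ether and the alkene.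

Step 6
Reactants: 11 3-[(4-methoxybenzyl)oxy]-3-[(Z)-oct-2-en-1-yl]cyclobutan-1-one
Product: 13 triethyl({(3S)-3-[(4-methoxybenzyl)oxy]-3-[(Z)-oct-2-en-1-yl]cyclobut-1-en-1-yl}oxy)silane, via lithium enolate 12 (not isolated)
Conditions: C2-symmetric bis(1-phenylethyl)amine (the enantiomer that gives (3S)-13, chosen by trial), n-BuLi, THF, 0 °C; Et3SiCl, −100 °C, then slow addition of 11; Et3N, cold aq. NaHCO3; rapid filtration over Et3N-treated silica, stored cold
Reagents that add atoms: chlorotriethylsilane, CC[Si](Cl)(CC)CC
Why: Proposed new method: the ketone has a mirror plane, so C12 becomes a stereocentre merely through the choice of the CH2 group that is deprotonated; the C2-symmetric amide should take one of the two enantiotopic pseudo-axial α-protons through the usual cyclic transition state (Li on the carbonyl oxygen, N at the proton), the longer octenyl chain sitting pseudo-equatorial and so fixing the face on which these protons lie, and the Et3SiCl already present should silylate enolate 12 at −100 °C before it can expel 4-methoxybenzyl oxide; the closest known reaction type is the enantioselective deprotonation with internal silyl chloride quench of 3-substituted cyclobutanones and 4-substituted cyclohexanones, which has not been shown for a ring carbon bearing an alkoxy and an alkyl group of similar size.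

Step 7
Reactants: 13 triethyl({(3S)-3-[(4-methoxybenzyl)oxy]-3-[(Z)-oct-2-en-1-yl]cyclobut-1-en-1-yl}oxy)silane; 14 chloroform
Product: 17 (S)-2-chloro-4-[(4-methoxybenzyl)oxy]-4-[(Z)-oct-2-en-1-yl]cyclopent-2-en-1-one, via dichlorocarbene 15 (not isolated), via dichlorobicyclo[2.1.0]pentane 16 (not isolated)
Conditions: CHCl3 (1.2 equiv), KOt-Bu (1.1 equiv, in portions), pentane, −40 to −10 °C; pH 7 phosphate buffer
Reagents that add atoms: none
Why: KOt-Bu deprotonates chloroform, the trichloromethyl anion loses chloride, and singlet carbene 15 adds in a concerted [2+1] manner to the C9=C11 enol ether bond of 13, forming C9–C10 and C10–C11. In the 5,5-dichlorobicyclo[2.1.0]pentane 16 the central C9–C11 bond should break at once in a disrotatory cyclopropyl-to-allyl opening with departure of the endo chloride, driven by ring strain and by the silyloxy lone pair, after which chloride removes the silyl group from the oxocarbenium ion and leaves the 2-chloroenone. The closest known reaction type is the dihalocarbene one-carbon ring expansion of cyclic silyl enol ethers to 2-haloenones, and the spontaneous opening matches the behaviour of dihalocarbene adducts of cyclobutenes. The five-membered ring C8–C12 therefore arises not by cyclisation but by a cycloaddition that sets a three-membered ring on the four-membered one, followed by electrocyclic cleavage of the shared bond. No lasting stereocentre is made: both bridgeheads of 16 return to sp2, so either face of the cyclobutene may be attacked, and C12 is not touched. The carbene must choose the enol ether over the C14=C15 alkene and the anisyl ring, which the donor oxygen on a strained alkene, about one equivalent of slowly added base and the low temperature secure; the cold also holds back conrotatory opening of the 3-alkoxycyclobutene, and the triethylsilyl group resists attack of tert-butoxide at silicon better than a trimethylsilyl group would.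

Step 8
Reactants: 18 methyl hex-5-enoate; 19 (E)-but-2-enal
Product: 20 methyl (E)-7-oxohept-5-enoate
Conditions: second-generation Grubbs catalyst (H2IMes)(PCy3)Cl2Ru=CHPh (2 mol %), 19 (4 equiv), CH2Cl2, 40 °C
Reagents that add atoms: none
Why: Olefin cross metathesis between a readily reacting terminal alkene and a slowly homodimerising electron-poor enal is selective for the cross product, and reversibility delivers the E enal.

Step 9
Reactants: 17 (S)-2-chloro-4-[(4-methoxybenzyl)oxy]-4-[(Z)-oct-2-en-1-yl]cyclopent-2-en-1-one; 20 methyl (E)-7-oxohept-5-enoate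
Product: 22 methyl (5E,14Z)-10-chloro-7-hydroxy-12-[(4-methoxybenzyl)oxy]-9-oxoprosta-5,10,14-trien-1-oate (C12 as in 17; mixture at C7 and C8), via lithium dienolate 21 (not isolated)
Conditions: LiN(i-Pr)2, THF, −78 °C, 15 min; 20, −78 °C; aq. NH4Cl at −78 °C
Reagents that add atoms: none
Why: C8 holds the only enolisable hydrogens of 17 (C12 is quaternary), so kinetic deprotonation gives the cross-conjugated enolate 21, which adds 1,2 to the aldehyde of 20 rather than to its ester (aldol addition); the new centres C7 and C8 arise as a mixture that step 10 erases, and the cold, short enolate lifetime keeps the C12 ether in place.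

Step 10
Reactants: 22 methyl (5E,14Z)-10-chloro-7-hydroxy-12-[(4-methoxybenzyl)oxy]-9-oxoprosta-5,10,14-trien-1-oate
Product: 24 methyl (5E,7E,12R,14Z)-10-chloro-12-[(4-methoxybenzyl)oxy]-9-oxoprosta-5,7,10,14-tetraen-1-oate, via C7 mesylate 23 (not isolated)
Conditions: MsCl, Et3N (excess), CH2Cl2, −20 °C to rt
Reagents that add atoms: methanesulfonyl chloride, CS(=O)(=O)Cl (its atoms sit only in 23 and leave again)
Why: The secondary allylic alcohol is mesylated and the acidic C8–H then allows E1cB loss of mesylate under the same amine, all C7/C8 diastereomers passing through one enolate; the 7E geometry, with the diene chain turned away from the C9 oxygen, should prevail as is usual for aldol condensations of 4,4-disubstituted cyclopentenones, and any 7Z isomer can be removed by chromatography.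

Step 11
Reactants: 24 methyl (5E,7E,12R,14Z)-10-chloro-12-[(4-methoxybenzyl)oxy]-9-oxoprosta-5,7,10,14-tetraen-1-oate
Product: 25 methyl (5E,7E,12R,14Z)-10-chloro-12-hydroxy-9-oxoprosta-5,7,10,14-tetraen-1-oate
Conditions: DDQ, CH2Cl2–pH 7 buffer, 0 °C to rt
Reagents that add atoms: none
Why: DDQ oxidises only the electron-rich benzylic position (oxidative 4-methoxybenzyl ether cleavage through the oxocarbenium ion and its hemiacetal), the electron-poor trienone and the isolated alkene are not attacked, and the C12–O bond is never broken, so the configuration is kept.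

Step 12
Reactants: 25 methyl (5E,7E,12R,14Z)-10-chloro-12-hydroxy-9-oxoprosta-5,7,10,14-tetraen-1-oate
Product: 26 methyl (5E,7E,12R,14Z)-12-acetoxy-10-chloro-9-oxoprosta-5,7,10,14-tetraen-1-oate
Conditions: Ac2O, DMAP, Et3N, CH2Cl2, rt
Reagents that add atoms: acetic anhydride, CC(=O)OC(C)=O
Why: DMAP-catalysed acylation reaches hindered tertiary alcohols of this type, and ionisation at C12 is disfavoured because both flanking alkenes are electron-poor, so the acetate forms with retention.

Compound list
1 | (Z)-non-3-en-1-ol | CCCCC/C=C\CCO | starting material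
2 | (Z)-non-3-enal (not isolated) | CCCCC/C=C\CC=O | intermediate
3 | (Z)-non-3-enoic acid | CCCCC/C=C\CC(=O)O | intermediate
4 | 4-methoxybenzyl alcohol | COc1ccc(CO)cc1 | starting material
5 | 4-methoxybenzyl (Z)-non-3-enoate | CCCCC/C=C\CC(=O)OCc1ccc(OC)cc1 | intermediate
6 | 1-{[(4Z)-deca-1,4-dien-2-yloxy]methyl}-4-methoxybenzene | CCCCC/C=C\CC(=C)OCc1ccc(OC)cc1 | intermediate
7 | trichloroacetyl chloride | ClC(Cl)(Cl)C(=O)Cl | starting material
8 | dichloroketene (not isolated) | ClC(Cl)=C=O | intermediate
9 | (±)-2,2-dichloro-3-[(4-methoxybenzyl)oxy]-3-[(Z)-oct-2-en-1-yl]cyclobutan-1-one (racemic) | CCCCC/C=C\CC1(OCc2ccc(OC)cc2)CC(=O)C1(Cl)Cl | intermediate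
10 | 2-chloro-3-[(4-methoxybenzyl)oxy]-3-[(Z)-oct-2-en-1-yl]cyclobutan-1-one (racemic diastereomer mixture, not isolated) | CCCCC/C=C\CC1(OCc2ccc(OC)cc2)CC(=O)C1Cl | intermediate
11 | 3-[(4-methoxybenzyl)oxy]-3-[(Z)-oct-2-en-1-yl]cyclobutan-1-one (achiral) | CCCCC/C=C\CC1(OCc2ccc(OC)cc2)CC(=O)C1 | intermediate
12 | lithium (3S)-3-[(4-methoxybenzyl)oxy]-3-[(Z)-oct-2-en-1-yl]cyclobut-1-en-1-olate (not isolated) | CCCCC/C=C\C[C@@]1(OCc2ccc(OC)cc2)C=C([O-])C1.[Li+] | intermediate
13 | triethyl({(3S)-3-[(4-methoxybenzyl)oxy]-3-[(Z)-oct-2-en-1-yl]cyclobut-1-en-1-yl}oxy)silane | CCCCC/C=C\C[C@@]1(OCc2ccc(OC)cc2)C=C(O[Si](CC)(CC)CC)C1 | intermediate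
14 | chloroform | ClC(Cl)Cl | starting material
15 | dichlorocarbene (not isolated) | Cl[C]Cl | intermediate
16 | 5,5-dichloro-3-[(4-methoxybenzyl)oxy]-3-[(Z)-oct-2-en-1-yl]-1-(triethylsilyloxy)bicyclo[2.1.0]pentane (C3 as in 13; either bridgehead face; not isolated) | CCCCC/C=C\C[C@@]1(OCc2ccc(OC)cc2)C2C(Cl)(Cl)C2(O[Si](CC)(CC)CC)C1 | intermediate
17 | (S)-2-chloro-4-[(4-methoxybenzyl)oxy]-4-[(Z)-oct-2-en-1-yl]cyclopent-2-en-1-one | CCCCC/C=C\C[C@@]1(OCc2ccc(OC)cc2)C=C(Cl)C(=O)C1 | intermediate
18 | methyl hex-5-enoate | C=CCCCC(=O)OC | starting material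
19 | (E)-but-2-enal | C/C=C/C=O | starting material
20 | methyl (E)-7-oxohept-5-enoate | O=C/C=C/CCCC(=O)OC | intermediate
21 | lithium C8 dienolate of 17 (not isolated) | CCCCC/C=C\C[C@@]1(OCc2ccc(OC)cc2)C=C(Cl)C([O-])=C1.[Li+] | intermediate
22 | methyl (5E,14Z)-10-chloro-7-hydroxy-12-[(4-methoxybenzyl)oxy]-9-oxoprosta-5,10,14-trien-1-oate (C12 as in 17; mixture at C7 and C8) | CCCCC/C=C\C[C@@]1(OCc2ccc(OC)cc2)C=C(Cl)C(=O)C1C(O)/C=C/CCCC(=O)OC | intermediate
23 | C7 methanesulfonate of 22 (not isolated) | CCCCC/C=C\C[C@@]1(OCc2ccc(OC)cc2)C=C(Cl)C(=O)C1C(OS(C)(=O)=O)/C=C/CCCC(=O)OC | intermediate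
24 | methyl (5E,7E,12R,14Z)-10-chloro-12-[(4-methoxybenzyl)oxy]-9-oxoprosta-5,7,10,14-tetraen-1-oate | CCCCC/C=C\C[C@@]1(OCc2ccc(OC)cc2)C=C(Cl)C(=O)/C1=C/C=C/CCCC(=O)OC | intermediate
25 | methyl (5E,7E,12R,14Z)-10-chloro-12-hydroxy-9-oxoprosta-5,7,10,14-tetraen-1-oate | CCCCC/C=C\C[C@@]1(O)C=C(Cl)C(=O)/C1=C/C=C/CCCC(=O)OC | intermediate
26 | methyl (5E,7E,12R,14Z)-12-acetoxy-10-chloro-9-oxoprosta-5,7,10,14-tetraen-1-oate | CCCCC/C=C\C[C@@]1(OC(C)=O)C=C(Cl)C(=O)/C1=C/C=C/CCCC(=O)OC | target

Total step count: 12. Longest linear sequence: 11 (steps 1–7 and 9–12; step 8 is the side branch).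

Steps most likely to fail

Step 6. The base may discriminate poorly between the two enantiotopic CH2 groups, because the ether oxygen and the octenyl CH2 differ little in size and the ring is only weakly puckered. Some enolate may also lose 4-methoxybenzyl oxide before it is silylated. The fallback gives up asymmetric induction, sets out from 11 and comes back at 17. Achiral LiN(i-Pr)2 with Et3SiCl as internal quench converts 11 through the racemic lithium enolate F1 into the racemic triethylsilyl enol ether F2. Chloroform and KOt-Bu as in step 7 carry this through the racemic dichlorobicyclopentane F3 to the racemic chloroenone F4. F4 is resolved by preparative chromatography on a cellulose-based chiral stationary phase, which its two chromophores make easy to follow. The (S)-enantiomer is 17 and the (R)-chloroenone F5 is set aside.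

Step 7. tert-Butoxide may strip the silyl group from the enol ether. Base or trichloromethyl anion may attack the freshly formed, base-sensitive enone. Excess carbene may also add to C14=C15. The fallback separates carbon insertion from chlorination, sets out from 13 and comes back at 17.
- One equivalent of Et2Zn/CH2I2 (Simmons–Smith reaction, the enol ether reacting first) gives the siloxybicyclo[2.1.0]pentane F6.
- FeCl3 in DMF at 0 °C oxidises the siloxycyclopropane, cleaves the central bond and delivers the ring-expanded 3-chlorocyclopentanone F7.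
- NaOAc in MeOH removes HCl to give the chlorine-free cyclopentenone F8.
- Nucleophilic epoxidation with H2O2/NaOH, which ignores the isolated alkene, gives the 10,11-epoxy ketone F9.
- LiCl/AcOH opens F9 at the less hindered, carbonyl-activated C10 to the chlorohydrin F10, which loses water to give 17.

Step 9. The cross-conjugated enolate may expel 4-methoxybenzyl oxide (E1cB towards a cyclopentadienone) in competition with the aldol addition, or the adduct may revert on work-up. The fallback removes the leaving group first, sets out from 17 and comes back at 25.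
- DDQ in wet CH2Cl2 frees the hydroxy chloroenone F11.
- Two equivalents of LiN(i-Pr)2 give the dilithium alkoxide enolate F12, in which the C12 oxygen can no longer leave.
- Addition to 20 gives the 7,12-diol F13.
- MsCl/Et3N reacts only at the secondary allylic hydroxyl to give the hydroxy mesylate F14, which eliminates under the amine to 25.

Further compounds
F1 | step 6 | racemic lithium enolate of 11 | CCCCC/C=C\CC1(OCc2ccc(OC)cc2)C=C([O-])C1.[Li+]
F2 | step 6 | racemic triethylsilyl enol ether (racemate of 13) | CCCCC/C=C\CC1(OCc2ccc(OC)cc2)C=C(O[Si](CC)(CC)CC)C1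
F3 | step 6 | racemic dichlorobicyclopentane (racemate of 16) | CCCCC/C=C\CC1(OCc2ccc(OC)cc2)C2C(Cl)(Cl)C2(O[Si](CC)(CC)CC)C1
F4 | step 6 | racemic chloroenone (racemate of 17) | CCCCC/C=C\CC1(OCc2ccc(OC)cc2)C=C(Cl)C(=O)C1
F5 | step 6 | (R)-2-chloro-4-[(4-methoxybenzyl)oxy]-4-[(Z)-oct-2-en-1-yl]cyclopent-2-en-1-one | CCCCC/C=C\C[C@]1(OCc2ccc(OC)cc2)C=C(Cl)C(=O)C1
F6 | step 7 | 3-[(4-methoxybenzyl)oxy]-3-[(Z)-oct-2-en-1-yl]-1-(triethylsilyloxy)bicyclo[2.1.0]pentane (C3 as in 13) | CCCCC/C=C\C[C@@]1(OCc2ccc(OC)cc2)C2CC2(O[Si](CC)(CC)CC)C1
F7 | step 7 | 3-chloro-4-[(4-methoxybenzyl)oxy]-4-[(Z)-oct-2-en-1-yl]cyclopentan-1-one (C4 as in 17; mixture at C3) | CCCCC/C=C\C[C@@]1(OCc2ccc(OC)cc2)C(Cl)CC(=O)C1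
F8 | step 7 | (S)-4-[(4-methoxybenzyl)oxy]-4-[(Z)-oct-2-en-1-yl]cyclopent-2-en-1-one | CCCCC/C=C\C[C@@]1(OCc2ccc(OC)cc2)C=CC(=O)C1
F9 | step 7 | 2,3-epoxy-4-[(4-methoxybenzyl)oxy]-4-[(Z)-oct-2-en-1-yl]cyclopentan-1-one (C4 as in 17; either epoxide face) | CCCCC/C=C\C[C@@]1(OCc2ccc(OC)cc2)C2OC2C(=O)C1
F10 | step 7 | 2-chloro-3-hydroxy-4-[(4-methoxybenzyl)oxy]-4-[(Z)-oct-2-en-1-yl]cyclopentan-1-one (C4 as in 17) | CCCCC/C=C\C[C@@]1(OCc2ccc(OC)cc2)C(O)C(Cl)C(=O)C1
F11 | step 9 | (S)-2-chloro-4-hydroxy-4-[(Z)-oct-2-en-1-yl]cyclopent-2-en-1-one | CCCCC/C=C\C[C@@]1(O)C=C(Cl)C(=O)C1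
F12 | step 9 | dilithium alkoxide enolate of F11 | CCCCC/C=C\C[C@@]1([O-])C=C(Cl)C([O-])=C1.[Li+].[Li+]
F13 | step 9 | methyl (5E,14Z)-10-chloro-7,12-dihydroxy-9-oxoprosta-5,10,14-trien-1-oate (C12 as in F11; mixture at C7 and C8) | CCCCC/C=C\C[C@@]1(O)C=C(Cl)C(=O)C1C(O)/C=C/CCCC(=O)OC
F14 | step 9 | C7 methanesulfonate of F13 | CCCCC/C=C\C[C@@]1(O)C=C(Cl)C(=O)C1C(OS(C)(=O)=O)/C=C/CCCC(=O)OC
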